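## The problem

CNP0248258.1 is an unsymmetrical dimer of two 2-(2-phenylethyl)chromones joined by a single ether oxygen. With the second chromone primed, this oxygen links C5 of a 5,6,7,8-tetrahydrochromone (ring A reduced) to the aromatic carbon C6' of the other unit, whose neighbouring C7' hydroxyl is free. The reduced ring carries four contiguous oxygenated stereocentres, 5S,6S,7R,8S: the aryloxy group on C5 and the hydroxyl on C8 lie on one face, the cis-6,7-diol on the other (5,6-trans, 6,7-cis, 7,8-trans). Because the 6,7-diol is cis and anti to O8, one stereocentre at C8 can set C6 and C7 by osmylation of a C6=C7 alkene, and the diol oxygens can then set C5 if the last substituent comes from their face. Only C8 therefore needs a reagent to fix absolute configuration. The molecule is sensitive: the C5–O bond is allylic to the C4a=C8a enol ether of the pyranone and ionizes with acid, the triol can dehydrate and re-aromatize ring A, the γ-pyranones open at C2 with hydroxide or alkoxide and bind Lewis acids at the carbonyl, and the C7' phenol is acidic. The enabling feature is that O–C6' and HO–C7' form a catechol monoether. If ring A is taken to its aromatic level (an 8-hydroxychromone), oxidation of the C8 phenol can be answered by the C7' hydroxyl adding to C5, which stores ring A as a cyclohexadienone with C5 spiro to a 1,3-benzodioxole and the ether oxygen already in place.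

## Retrosynthesis

**C5–H (with C5–O7' restored).** Target 22 is read as the product of a reductive opening of a spiro ketal, which leads through the silylated intermediate 21 to ketal 20. The neighbouring cut, C5–O6' by etherification of a C5 carbinol, would need a complete chiral tetrol and a substitution at a hindered, ionizable carbon. The ketal cut keeps the ether oxygen on C5 from the aromatic stage onward, and 20 has one stereocentre less to control because spiro C5 is erased on opening. The forward reaction must ionize toward O7' and not O6'. That is expected because O7' is para to the acyl carbon C4a' and behaves as a phenylogous carboxylate oxygen. It must also place hydrogen on C5 from the diol face, which is why O6 and O7 carry Si–H groups in 20.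

**O–Si, then C6–O and C7–O.** Removing the two dimethylsilyl groups gives diol 19, and removing the cis-diol gives alkene 18. A cis-diol anti to an allylic oxygen maps directly onto osmylation, whereas an epoxide route would give a trans-diol. Compound 18 has only C8 as a controlling stereocentre. The forward step needs face selectivity from the C8 substituent alone, since C5 carries one ketal oxygen on each face. For that reason O8 bears a bulky silyl group without Si–H in 18, which also keeps the later hydride delivery confined to the lower face.

**O8–Si and C8–H.** Desilylation gives dienol 17, and removal of the C8 hydrogen gives the cross-conjugated ketone 16. This is the one place where absolute configuration enters. The two arms of the ketone differ clearly (fully substituted C8a against C7–H), which suits an oxazaborolidine-catalysed reduction. Compound 16 has no stereocentre that must be controlled. The forward step must be a clean 1,2-reduction next to two unreactive pyranone carbonyls, and it must avoid acid, which would re-aromatize the dienol.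

**C5–O7' (key disconnection).** Cutting the second ketal bond and returning ring A to the aromatic level gives the diaryl ether 15, a flat, achiral bis-chromone. This removes every stereocentre and reduces the problem to joining two aromatic chromones. The forward step is an oxidative dearomatization in which the C8 phenol is oxidized and the C7' hydroxyl closes the dioxole on C5. It must select ring A over ring B and C5 over C7.

**O–CH3, O–CH2Ph and C5–O6'.** Two ether protecting groups lead back to 14, and the diaryl ether bond is cut at C5 to give fluoride 8 and phenol 13. The cut is made on the ring A side because C5 is ortho to the C4 carbonyl and can undergo nucleophilic aromatic substitution, whereas C6' of ring B has no such activation. The two halves are of equal size, so the route is convergent. The forward step must overcome the donor effect of the C8 methoxy group para to fluorine.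

**Pyranone of ring A and the aryl–acetyl bond.** Chromone 8 is cut at C2–C3 and O1–C2 to acetophenone 5 and ester 6 (Claisen condensation, then cyclodehydration). Ketone 5 is cut at the aryl–acetyl bond to the MOM ether 2 and on to phenol 1. The position between fluorine and the protected oxygen is the one addressed by directed ortho-metalation, which avoids the para-selectivity expected from a Fries rearrangement.

**Pyranone of ring B.** Chromone 13 is cut in the same way to acetophenone 11 and ester 6. Ketone 11 comes from triol 9 through benzyl ether 10, using the acidity order of the three hydroxyls (C4 most acidic, C2 hydrogen-bonded).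

## Roads not taken

Alternative 1: Ring B is built last around the finished ether. The cut is the C6'–C7' bond of the aromatic ring. In the forward direction, photolysis of diazo ketone A1 triggers a Wolff rearrangement to ketene A2, whose ketene carbon becomes C7'. A 6π-electrocyclization onto the enol ether carbon C6' and tautomerization then give the protected target A3 with the 7'-phenol free. Its merits are real: the C5–O bond is made as an ordinary enol ether of a defined carbinol, so C5 is never at risk, and the free hydroxyl appears exactly at C7' with no regiochemical question. Its weak points are the substrate and the light. A1 needs a complete, protected chiral tetrahydrochromone plus a vinylation of its hindered C5 hydroxyl and a diazoacetyl pyranone. Two pyranone chromophores compete for the photons and can undergo cycloaddition of their own. In stereochemical safety at C5 this road is better than the chosen plan. The chosen plan sets against it a flat aromatic precursor reached in eight steps and one catalytic reduction as the only source of chirality.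

Alternative 2: The aryl ether oxygen is moved from C8 to C5 while the carbocycle closes. The cuts are O–C5 and C5–C6. In the forward direction, tosylhydrazone A4 is decomposed and a dirhodium tetracarboxylate catalyst generates a carbene at C5. The aryl ether oxygen on C8 traps it, and the oxonium ylide undergoes a [2,3]-shift through the (Z)-vinylsilane to give A5, the trans-5-aryloxy-6-silyl dihydrochromone with a C7=C8 alkene. The attraction is that the ether bond and the 5,6-trans relationship are set together in one concerted event, where the chosen plan relies on an unproven delivered hydride. Several points weigh against it for this target. An aryl ether oxygen is a poor nucleophile for ylide formation, so cyclopropanation of the vinylsilane, C–H insertion and a [1,2]-shift compete. The sense of chirality transfer from the C8 stereocentre of A4 depends on the envelope of the five-membered ylide and cannot be fixed on paper, which is why that centre is left open here. After A5 the silicon must be oxidized and, more seriously, the 7,8-trans-diol cannot come from osmylation of C7=C8 and needs an epoxidation and a regioselective opening. The chosen plan fits the cis-6,7-diol to osmylation directly and reaches its key substrate far more quickly.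

Alternative 3: The pyranone of ring A is fused last onto a finished cyclohexane. The cuts are C4–C4a and O1–C8a. In the forward direction, heating dioxinone A7 releases acylketene A8, which adds across the enol ether double bond of A6 between C4a and C8a, and loss of methanol from C8a gives the protected target A9. This is the most conservative road stereochemically: all four stereocentres and the ether are set by standard reactions on a cyclohexane before any sensitive tetrahydrochromone exists, and the annulation belongs to a known reaction class. In that respect it is better than the chosen plan. Its price is length and one awkward step. A6 is a chiral, fully oxygenated cyclohexenyl enol ether that already carries the aryl ether, and it would take a long chiral-pool or desymmetrization sequence to prepare. The thermolysis must also form a tetrasubstituted pyranone next to an allylic aryl ether that can eliminate at the temperature needed to open the dioxinone. The chosen plan offers brevity and convergence but accepts two steps without direct precedent.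

Key step: step 9

Assumption (step 10): the fully substituted C8a arm of ketone 16 is taken as the large group and the C7–H arm as the small one, as in 2-substituted cyclohex-2-enones; on that basis the (R)-oxazaborolidine gives the 8S alcohol.

Assumption (compounds 16–21): 16–20 are carried as both C5 epimers (spiro carbon undefined in the SMILES), and 21 is drawn for hydride transfer from the silane on O7; transfer from the silane on O6 would give its isomer and the same product 22.

## Route

Step 1
Reactants: 1 5-fluoro-2-methoxyphenol
Product: 2 4-fluoro-1-methoxy-2-(methoxymethoxy)benzene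
Conditions: MOMCl, iPr2NEt, CH2Cl2, 0 °C → rt
Reagents that add atoms: chloromethyl methyl ether, COCCl
Why: O-Alkylation of the phenol to its methoxymethyl acetal; the MOM ether is the directing group for the metalation in step 2.

Step 2
Reactants: 2 4-fluoro-1-methoxy-2-(methoxymethoxy)benzene
Product: 5 1-(6-fluoro-2-hydroxy-3-methoxyphenyl)ethanone, via aryllithium 3 (not isolated), via MOM-protected ketone 4 (not isolated)
Conditions: n-BuLi, THF, −78 °C; MeC(O)N(OMe)Me, −78 → 0 °C; then 3 M HCl, MeOH, 50 °C
Reagents that add atoms: N-methoxy-N-methylacetamide, CC(=O)N(C)OC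
Why: Directed ortho-metalation: the C–H between fluorine and the MOM ether is acidified by both groups and is lithiated selectively at −78 °C, where the ortho-fluoroaryllithium does not yet lose LiF. The N-methoxy-N-methyl amide forms a chelated adduct that releases the ketone only on work-up, and acidic methanol then cleaves the MOM acetal next to the carbonyl.

Step 3
Reactants: 5 1-(6-fluoro-2-hydroxy-3-methoxyphenyl)ethanone; 6 ethyl 3-phenylpropanoate
Product: 8 5-fluoro-8-methoxy-2-(2-phenylethyl)chromen-4-one, via 1,3-diketone 7 (not isolated)
Conditions: NaH, THF, 65 °C; then conc. HCl, MeOH, 65 °C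
Reagents that add atoms: none
Why: Crossed Claisen condensation of the ketone enolate with the ester gives the 1,3-diketone, which in acid closes through the phenol oxygen and dehydrates to the 4-pyranone (chromone cyclodehydration). During the basic stage the phenol is a phenoxide, which makes the ring electron-rich and keeps the diketonate oxygen from displacing the ortho fluoride.

Step 4
Reactants: 9 1-(2,4,5-trihydroxyphenyl)ethanone
Product: 10 1-[4-(benzyloxy)-2,5-dihydroxyphenyl]ethanone
Conditions: BnBr, NaHCO3, DMF, 40 °C, argon
Reagents that add atoms: benzyl bromide, BrCc1ccccc1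
Why: Williamson ether synthesis under a weak base: only the C4 hydroxyl, para to the acetyl group, is acidic enough for NaHCO3, the C2 hydroxyl is held in a hydrogen bond to the carbonyl and the C5 hydroxyl is the least acidic. Air is excluded because the substrate is a hydroxyhydroquinone.

Step 5
Reactants: 10 1-[4-(benzyloxy)-2,5-dihydroxyphenyl]ethanone
Product: 11 1-[4-(benzyloxy)-2-hydroxy-5-(methoxymethoxy)phenyl]ethanone
Conditions: MOMCl, iPr2NEt, CH2Cl2, 0 °C
Reagents that add atoms: chloromethyl methyl ether, COCCl
Why: Acetal protection of the only free, non-chelated phenol; the hydrogen-bonded C2 hydroxyl does not react with an amine base at 0 °C. This avoids an oxidation-prone hydroquinone dianion in step 6.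

Step 6
Reactants: 11 1-[4-(benzyloxy)-2-hydroxy-5-(methoxymethoxy)phenyl]ethanone; 6 ethyl 3-phenylpropanoate
Product: 13 7-(benzyloxy)-6-hydroxy-2-(2-phenylethyl)chromen-4-one, via 1,3-diketone 12 (not isolated)
Conditions: NaH, THF, 65 °C; then conc. HCl, MeOH, 65 °C
Reagents that add atoms: none
Why: Claisen condensation and acid cyclodehydration as in step 3; the acidic methanol also removes the MOM acetal and frees the C6 hydroxyl, while the benzyl ether is stable.

Step 7
Reactants: 8 5-fluoro-8-methoxy-2-(2-phenylethyl)chromen-4-one; 13 7-(benzyloxy)-6-hydroxy-2-(2-phenylethyl)chromen-4-one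
Product: 14 5-{[7-(benzyloxy)-4-oxo-2-(2-phenylethyl)chromen-6-yl]oxy}-8-methoxy-2-(2-phenylethyl)chromen-4-one
Conditions: Cs2CO3, DMSO, 110 °C
Reagents that add atoms: none
Why: Nucleophilic aromatic substitution by addition–elimination: the C4 carbonyl ortho to C5 takes up the charge of the anionic σ-adduct and fluoride is the best leaving group for this mechanism. The para methoxy group slows the reaction, hence the dipolar solvent, the cesium phenoxide and heat under anhydrous conditions that spare the pyranones.

Step 8
Reactants: 14 5-{[7-(benzyloxy)-4-oxo-2-(2-phenylethyl)chromen-6-yl]oxy}-8-methoxy-2-(2-phenylethyl)chromen-4-one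
Product: 15 8-hydroxy-5-{[7-hydroxy-4-oxo-2-(2-phenylethyl)chromen-6-yl]oxy}-2-(2-phenylethyl)chromen-4-one
Conditions: BBr3, CH2Cl2, −78 → 0 °C; aq. NaHCO3
Reagents that add atoms: none
Why: Lewis-acid ether cleavage: bromide attacks the O-methyl and O-benzyl carbons of the boron-complexed ethers and frees both phenols in one operation. The diaryl ether and the pyranones do not react.

Step 9
Reactants: 15 8-hydroxy-5-{[7-hydroxy-4-oxo-2-(2-phenylethyl)chromen-6-yl]oxy}-2-(2-phenylethyl)chromen-4-one
Product: 16 2,6'-bis(2-phenylethyl)spiro[chromene-5,2'-[1,3]dioxolo[4,5-g]chromene]-4,8,8'-trione (spiro quinone monoketal: ring A as the 8-oxo-6,7-ene, C5 spiro to the benzodioxole of ring B; racemic at C5)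
Conditions: PhI(OAc)2, (CF3)2CHOH, 4 Å MS, 0 °C
Reagents that add atoms: none
Why: Proposed new method: Ligand exchange places the C8 phenol oxygen on trivalent iodine, and reductive loss of iodobenzene leaves a phenoxonium ion whose positive charge sits mainly on the para carbon C5, where the aryloxy oxygen O6' stabilizes it. The C7' hydroxyl, held ortho to O6', adds to C5 and closes the five-membered 1,3-benzodioxole in a 5-exo-trig mode, giving the cyclohexadienone with C5 as a spiro ketal carbon. The closest known reaction type is the hypervalent iodine oxidation of 4-alkoxy- and 4-aryloxyphenols to quinone monoketals, including cases where a tethered alcohol or acid closes a spiro ring; a phenol on the aryloxy ring as internal nucleophile and a chromone-fused hydroquinone as substrate have not been shown. The new stereocentre C5 forms as a racemate, and no control is sought because it is destroyed in step 14. The step needs selectivity between the two phenols and for para over ortho capture: ring A is a hydroquinone monoether and much more electron-rich than ring B, whose phenol is para to the acyl carbon C4a', and the aryloxy substituent directs the nucleophile to C5 and not to C7. Capture by solvent or acetate is countered by the weakly nucleophilic fluoroalcohol, the sieves and the intramolecular five-ring closure, and an acetate adduct at C5 would re-ionize and end in the same ketal.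

Step 10
Reactants: 16 2,6'-bis(2-phenylethyl)spiro[chromene-5,2'-[1,3]dioxolo[4,5-g]chromene]-4,8,8'-trione
Product: 17 (8S)-8-hydroxy-2,6'-bis(2-phenylethyl)-8H-spiro[chromene-5,2'-[1,3]dioxolo[4,5-g]chromene]-4,8'-dione (both C5 epimers)
Conditions: (R)-2-methyl-CBS-oxazaborolidine, catecholborane, CH2Cl2/toluene, −78 °C; MeOH, pH 7 buffer
Reagents that add atoms: none
Why: Corey–Bakshi–Shibata reduction: the ketone binds the catalyst boron through the lone pair on the side of C7–H, and the coordinated borane delivers hydride to one face, which sets C8 as S. Only the cross-conjugated C8 ketone reacts because the two pyranone carbonyls are vinylogous esters. The spiro centre is remote and carries one oxygen on each face, so both C5 epimers should be reduced in the same sense.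

Step 11
Reactants: 17 (8S)-8-hydroxy-2,6'-bis(2-phenylethyl)-8H-spiro[chromene-5,2'-[1,3]dioxolo[4,5-g]chromene]-4,8'-dione
Product: 18 (8S)-8-[(tert-butyldimethylsilyl)oxy]-2,6'-bis(2-phenylethyl)-8H-spiro[chromene-5,2'-[1,3]dioxolo[4,5-g]chromene]-4,8'-dione (both C5 epimers)
Conditions: TBSCl, imidazole, DMF, 0 °C → rt
Reagents that add atoms: tert-butyldimethylsilyl chloride, CC(C)(C)[Si](C)(C)Cl
Why: Silyl ether formation under non-acidic conditions, which the acid-sensitive dienol ketal requires. The bulky group screens the upper face in step 12, and because it has no Si–H it cannot deliver hydride to the wrong face in step 14.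

Step 12
Reactants: 18 (8S)-8-[(tert-butyldimethylsilyl)oxy]-2,6'-bis(2-phenylethyl)-8H-spiro[chromene-5,2'-[1,3]dioxolo[4,5-g]chromene]-4,8'-dione
Product: 19 (6S,7R,8S)-8-[(tert-butyldimethylsilyl)oxy]-6,7-dihydroxy-2,6'-bis(2-phenylethyl)-7,8-dihydro-6H-spiro[chromene-5,2'-[1,3]dioxolo[4,5-g]chromene]-4,8'-dione (cis-diol anti to the silyloxy group; both C5 epimers)
Conditions: OsO4 (cat.), NMO, acetone/H2O, 0 °C → rt
Reagents that add atoms: osmium tetroxide, O=[Os](=O)(=O)=O; 4-methylmorpholine N-oxide, C[N+]1([O-])CCOCC1; water, O
Why: Upjohn dihydroxylation: syn addition of OsO4 to C6=C7, the only alkene that is neither tetrasubstituted nor part of a vinylogous ester. Attack should come anti to the allylic silyloxy group, since the C5 end offers one ketal oxygen on each face and C8 is then the only bias; this sets C6 and C7.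

Step 13
Reactants: 19 (6S,7R,8S)-8-[(tert-butyldimethylsilyl)oxy]-6,7-dihydroxy-2,6'-bis(2-phenylethyl)-7,8-dihydro-6H-spiro[chromene-5,2'-[1,3]dioxolo[4,5-g]chromene]-4,8'-dione
Product: 20 6,7-bis-O-(dimethylsilyl) ether of 19 (configuration at C6, C7 and C8 unchanged; used crude)
Conditions: (HMe2Si)2NH, THF, 50 °C; evaporate
Reagents that add atoms: 1,1,3,3-tetramethyldisilazane, C[SiH](C)N[SiH](C)C
Why: O-Silylation of alcohols with a disilazane, with ammonia as the only by-product, places an Si–H group on each oxygen of the lower face. The labile product is not chromatographed.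

Step 14
Reactants: 20 6,7-bis-O-(dimethylsilyl) ether of 19
Product: 22 (5S,6S,7R,8S)-6,7,8-trihydroxy-5-{[7-hydroxy-4-oxo-2-(2-phenylethyl)chromen-6-yl]oxy}-2-(2-phenylethyl)-5,6,7,8-tetrahydrochromen-4-one (CNP0248258.1), via persilylated ether 21 (not isolated)
Conditions: Me3SiOTf, 2,6-di-tert-butyl-4-methylpyridine, CH2Cl2, −78 → −40 °C; then HF·pyridine, THF, 0 °C → rt
Reagents that add atoms: none
Why: Proposed new method: Silylation of the ring B pyranone carbonyl by Me3SiOTf turns O7' into the leaving group of a phenylogous silyl ester, so the ketal should ionize by loss of O7' to a C5 oxocarbenium ion stabilized by O6' and, through C4a=C8a, by O1; the Si–H groups on O6 and O7 lie on one face and deliver hydride through five- and six-membered transition states, which puts hydrogen on C5 cis to the diol and leaves the aryloxy group trans to O6 and cis to O8 (C5 = S) from either spiro epimer. The closest known reaction types are the Lewis-acid-promoted intramolecular hydrosilylation of β-silyloxy ketones and the reductive opening of ketals by silanes with silyl triflates; tethered delivery to a ketal-derived cation has not been shown on this substrate class. HF·pyridine then removes all silyl groups without the base that the pyranones and the C7' phenol would not tolerate.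

## Compound list

1 | 5-fluoro-2-methoxyphenol | COc1ccc(F)cc1O | starting material
2 | 4-fluoro-1-methoxy-2-(methoxymethoxy)benzene | COCOc1cc(F)ccc1OC | intermediate
3 | [6-fluoro-3-methoxy-2-(methoxymethoxy)phenyl]lithium | [Li]c1c(F)ccc(OC)c1OCOC | intermediate (not isolated)
4 | 1-[6-fluoro-3-methoxy-2-(methoxymethoxy)phenyl]ethanone | CC(=O)c1c(F)ccc(OC)c1OCOC | intermediate (not isolated)
5 | 1-(6-fluoro-2-hydroxy-3-methoxyphenyl)ethanone | CC(=O)c1c(F)ccc(OC)c1O | intermediate
6 | ethyl 3-phenylpropanoate | CCOC(=O)CCc1ccccc1 | starting material
7 | 1-(6-fluoro-2-hydroxy-3-methoxyphenyl)-5-phenylpentane-1,3-dione | O=C(CC(=O)CCc1ccccc1)c1c(F)ccc(OC)c1O | intermediate (not isolated)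
8 | 5-fluoro-8-methoxy-2-(2-phenylethyl)chromen-4-one | COc1ccc(F)c2c(=O)cc(CCc3ccccc3)oc12 | intermediate
9 | 1-(2,4,5-trihydroxyphenyl)ethanone (2,4,5-trihydroxyacetophenone) | CC(=O)c1cc(O)c(O)cc1O | starting material
10 | 1-[4-(benzyloxy)-2,5-dihydroxyphenyl]ethanone | CC(=O)c1cc(O)c(OCc2ccccc2)cc1O | intermediate
11 | 1-[4-(benzyloxy)-2-hydroxy-5-(methoxymethoxy)phenyl]ethanone | CC(=O)c1cc(OCOC)c(OCc2ccccc2)cc1O | intermediate
12 | 1-[4-(benzyloxy)-2-hydroxy-5-(methoxymethoxy)phenyl]-5-phenylpentane-1,3-dione | O=C(CC(=O)CCc1ccccc1)c1cc(OCOC)c(OCc2ccccc2)cc1O | intermediate (not isolated)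
13 | 7-(benzyloxy)-6-hydroxy-2-(2-phenylethyl)chromen-4-one | O=c1cc(CCc2ccccc2)oc2cc(OCc3ccccc3)c(O)cc12 | intermediate
14 | 5-{[7-(benzyloxy)-4-oxo-2-(2-phenylethyl)chromen-6-yl]oxy}-8-methoxy-2-(2-phenylethyl)chromen-4-one | COc1ccc(Oc2cc3c(=O)cc(CCc4ccccc4)oc3cc2OCc2ccccc2)c2c(=O)cc(CCc3ccccc3)oc12 | intermediate
15 | 8-hydroxy-5-{[7-hydroxy-4-oxo-2-(2-phenylethyl)chromen-6-yl]oxy}-2-(2-phenylethyl)chromen-4-one | O=c1cc(CCc2ccccc2)oc2c(O)ccc(Oc3cc4c(=O)cc(CCc5ccccc5)oc4cc3O)c12 | intermediate
16 | 2,6'-bis(2-phenylethyl)spiro[chromene-5,2'-[1,3]dioxolo[4,5-g]chromene]-4,8,8'-trione, racemic at C5 | O=C1C=CC2(Oc3cc4c(=O)cc(CCc5ccccc5)oc4cc3O2)c2c1oc(CCc1ccccc1)cc2=O | intermediate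
17 | (8S)-8-hydroxy-2,6'-bis(2-phenylethyl)-8H-spiro[chromene-5,2'-[1,3]dioxolo[4,5-g]chromene]-4,8'-dione, both C5 epimers | O[C@H]1C=CC2(Oc3cc4c(=O)cc(CCc5ccccc5)oc4cc3O2)c2c1oc(CCc1ccccc1)cc2=O | intermediate
18 | (8S)-8-[(tert-butyldimethylsilyl)oxy]-2,6'-bis(2-phenylethyl)-8H-spiro[chromene-5,2'-[1,3]dioxolo[4,5-g]chromene]-4,8'-dione, both C5 epimers | CC(C)(C)[Si](C)(C)O[C@H]1C=CC2(Oc3cc4c(=O)cc(CCc5ccccc5)oc4cc3O2)c2c1oc(CCc1ccccc1)cc2=O | intermediate
19 | (6S,7R,8S)-8-[(tert-butyldimethylsilyl)oxy]-6,7-dihydroxy-2,6'-bis(2-phenylethyl)-7,8-dihydro-6H-spiro[chromene-5,2'-[1,3]dioxolo[4,5-g]chromene]-4,8'-dione, both C5 epimers | O=c1cc(CCc2ccccc2)oc2c1C1(Oc3cc4c(=O)cc(CCc5ccccc5)oc4cc3O1)[C@@H](O)[C@@H](O)[C@@H]2O[Si](C)(C)C(C)(C)C | intermediate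
20 | 6,7-bis-O-(dimethylsilyl) ether of 19 | O=c1cc(CCc2ccccc2)oc2c1C1(Oc3cc4c(=O)cc(CCc5ccccc5)oc4cc3O1)[C@@H](O[SiH](C)C)[C@@H](O[SiH](C)C)[C@@H]2O[Si](C)(C)C(C)(C)C | intermediate
21 | target 22 carrying SiMe3 on O7', SiMe2H on O6, SiMe2OTf on O7 and tert-butyldimethylsilyl on O8 (C5–C8 configured as in 22) | O=c1cc(CCc2ccccc2)oc2c1[C@H](Oc1cc3c(=O)cc(CCc4ccccc4)oc3cc1O[Si](C)(C)C)[C@@H](O[SiH](C)C)[C@@H](O[Si](C)(C)OS(=O)(=O)C(F)(F)F)[C@@H]2O[Si](C)(C)C(C)(C)C | intermediate (not isolated)
22 | (5S,6S,7R,8S)-6,7,8-trihydroxy-5-{[7-hydroxy-4-oxo-2-(2-phenylethyl)chromen-6-yl]oxy}-2-(2-phenylethyl)-5,6,7,8-tetrahydrochromen-4-one | O=c1cc(CCc2ccccc2)oc2c1[C@H](Oc1cc3c(=O)cc(CCc4ccccc4)oc3cc1O)[C@@H](O)[C@@H](O)[C@@H]2O | target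

## Step count and risks

Total: 14 steps. Longest linear sequence: 11 steps (steps 1–3 or 4–6, then 7–14).

**Step 9 (key step, new method).** The phenoxonium ion may be captured by acetate or traces of water before O7' reaches C5, which would end in hydrolysis to the quinone and loss of ring B. The acetic acid formed may also re-open the ketal. Fallback with known chemistry, setting out from 15 and returning at 16: the oxidation is run in methanol (PhI(OAc)2, MeOH, 0 °C), the standard oxidative methoxylation of para-oxygenated phenols. This gives the mixed methyl aryl quinone monoketal 5-{[7-hydroxy-4-oxo-2-(2-phenylethyl)chromen-6-yl]oxy}-5-methoxy-2-(2-phenylethyl)chromene-4,8-dione F1. A separate acid-catalysed transketalization (pyridinium p-toluenesulfonate, toluene, 4 Å MS) then lets the C7' hydroxyl displace methanol and close the dioxole to 16.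

**Step 14 (new method).** Ionization may occur on the wrong oxygen (O6' leaving) and give the regioisomeric ether. The cation may lose the C6 proton and go on to aromatize, or the benzodioxole-type ketal may not ionize at all at low temperature. Fallback with known chemistry, setting out from 19 and returning at 22, at the price of giving up the ring B unit held in the ketal:
- Aqueous trifluoroacetic acid hydrolyses the spiro ketal to the 5-ketone (6S,7R,8S)-8-[(tert-butyldimethylsilyl)oxy]-6,7-dihydroxy-2-(2-phenylethyl)-7,8-dihydro-6H-chromene-4,5-dione F2.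
- 2,2-Dimethoxypropane with pyridinium p-toluenesulfonate gives its 6,7-acetonide F3.
- NaBH4/CeCl3 (Luche reduction) attacks C5 from the face away from the acetonide and gives the 5-alcohol cis to the acetonide oxygens F4.
- Mitsunobu etherification with phenol 13 (PPh3, diisopropyl azodicarboxylate) inverts C5 and gives the fully protected 5-aryl ether F5.
- Aqueous HCl in methanol removes the acetonide and the silyl group to give the 7'-O-benzyl ether of the target F6, and hydrogenolysis (H2, Pd on carbon) gives 22.

**Step 7.** The substitution may be too slow because the C8 methoxy group feeds electron density into C5, so base-induced degradation of the pyranones (attack at C2, condensation through the side-chain dienolate) could outrun it. Fallback, setting out from phenol 13 and returning at 14, replaces the addition–elimination by a copper-catalysed Ullmann coupling with a bromide made from commercial 5-bromo-2-methoxyphenol by the sequence of steps 1–3: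
- MOM protection gives 4-bromo-1-methoxy-2-(methoxymethoxy)benzene F7.
- Deprotonation between bromine and the MOM ether with LiN(iPr)2 at −78 °C gives the aryllithium [6-bromo-3-methoxy-2-(methoxymethoxy)phenyl]lithium F8.
- N-Methoxy-N-methylacetamide gives 1-[6-bromo-3-methoxy-2-(methoxymethoxy)phenyl]ethanone F9, and HCl in methanol gives 1-(6-bromo-2-hydroxy-3-methoxyphenyl)ethanone F10.
- Claisen condensation with 6 gives 1-(6-bromo-2-hydroxy-3-methoxyphenyl)-5-phenylpentane-1,3-dione F11, and acid closes it to 5-bromo-8-methoxy-2-(2-phenylethyl)chromen-4-one F12.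
- CuI, picolinic acid and K3PO4 in DMSO at 90 °C couple F12 with 13 to give 14.

**Step 10.** Boron Lewis acids may promote loss of aryloxide from C5 together with the C8 proton, which re-aromatizes the dienol to the diaryl ether. The two arms of the ketone may also be discriminated less well than assumed. Fallback, setting out from 16 and returning at 17, separates reduction from stereocontrol. Luche reduction (NaBH4, CeCl3·7H2O, MeOH, −78 °C) gives the alcohol racemic at C8, 8-hydroxy-2,6'-bis(2-phenylethyl)-8H-spiro[chromene-5,2'-[1,3]dioxolo[4,5-g]chromene]-4,8'-dione F13. A lipase-catalysed kinetic resolution (Burkholderia cepacia lipase, vinyl acetate) should, by the usual enantiopreference of lipases for secondary alcohols, acylate the 8R alcohol to the (8R)-acetate F14 and leave 17.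

## Further compounds

F1 | step 9 | 5-{[7-hydroxy-4-oxo-2-(2-phenylethyl)chromen-6-yl]oxy}-5-methoxy-2-(2-phenylethyl)chromene-4,8-dione (racemic) | COC1(Oc2cc3c(=O)cc(CCc4ccccc4)oc3cc2O)C=CC(=O)c2oc(CCc3ccccc3)cc(=O)c21
F2 | step 14 | (6S,7R,8S)-8-[(tert-butyldimethylsilyl)oxy]-6,7-dihydroxy-2-(2-phenylethyl)-7,8-dihydro-6H-chromene-4,5-dione | O=c1cc(CCc2ccccc2)oc2c1C(=O)[C@@H](O)[C@@H](O)[C@@H]2O[Si](C)(C)C(C)(C)C
F3 | step 14 | 6,7-O-isopropylidene derivative of F2 | O=c1cc(CCc2ccccc2)oc2c1C(=O)[C@H]1OC(C)(C)O[C@H]1[C@@H]2O[Si](C)(C)C(C)(C)C
F4 | step 14 | 5-alcohol from F3, hydroxyl cis to the acetonide oxygens | O=c1cc(CCc2ccccc2)oc2c1[C@@H](O)[C@H]1OC(C)(C)O[C@H]1[C@@H]2O[Si](C)(C)C(C)(C)C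
F5 | step 14 | 7'-O-benzyl 6,7-O-isopropylidene 8-O-(tert-butyldimethylsilyl) derivative of 22 | O=c1cc(CCc2ccccc2)oc2c1[C@H](Oc1cc3c(=O)cc(CCc4ccccc4)oc3cc1OCc1ccccc1)[C@H]1OC(C)(C)O[C@H]1[C@@H]2O[Si](C)(C)C(C)(C)C
F6 | step 14 | 7'-O-benzyl ether of 22 | O=c1cc(CCc2ccccc2)oc2c1[C@H](Oc1cc3c(=O)cc(CCc4ccccc4)oc3cc1OCc1ccccc1)[C@@H](O)[C@@H](O)[C@@H]2O
F7 | step 7 | 4-bromo-1-methoxy-2-(methoxymethoxy)benzene | COCOc1cc(Br)ccc1OC
F8 | step 7 | [6-bromo-3-methoxy-2-(methoxymethoxy)phenyl]lithium | [Li]c1c(Br)ccc(OC)c1OCOC
F9 | step 7 | 1-[6-bromo-3-methoxy-2-(methoxymethoxy)phenyl]ethanone | CC(=O)c1c(Br)ccc(OC)c1OCOC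
F10 | step 7 | 1-(6-bromo-2-hydroxy-3-methoxyphenyl)ethanone | CC(=O)c1c(Br)ccc(OC)c1O
F11 | step 7 | 1-(6-bromo-2-hydroxy-3-methoxyphenyl)-5-phenylpentane-1,3-dione | O=C(CC(=O)CCc1ccccc1)c1c(Br)ccc(OC)c1O
F12 | step 7 | 5-bromo-8-methoxy-2-(2-phenylethyl)chromen-4-one | COc1ccc(Br)c2c(=O)cc(CCc3ccccc3)oc12
F13 | step 10 | 8-hydroxy-2,6'-bis(2-phenylethyl)-8H-spiro[chromene-5,2'-[1,3]dioxolo[4,5-g]chromene]-4,8'-dione, racemic at C8 | OC1C=CC2(Oc3cc4c(=O)cc(CCc5ccccc5)oc4cc3O2)c2c1oc(CCc1ccccc1)cc2=O
F14 | step 10 | (8R)-8-acetoxy-2,6'-bis(2-phenylethyl)-8H-spiro[chromene-5,2'-[1,3]dioxolo[4,5-g]chromene]-4,8'-dione | CC(=O)O[C@@H]1C=CC2(Oc3cc4c(=O)cc(CCc5ccccc5)oc4cc3O2)c2c1oc(CCc1ccccc1)cc2=O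
A1 | alternative 1 | 6,7-O-isopropylidene 8-O-methoxymethyl tetrahydrochromone whose O5 carries an (E)-2-[2-(diazoacetyl)-4-oxo-6-(2-phenylethyl)pyran-3-yl]ethenyl group | O=c1cc(CCc2ccccc2)oc2c1[C@H](O/C=C/c1c(C(=O)C=[N+]=[N-])oc(CCc3ccccc3)cc1=O)[C@@H](OC(C)(C)O3)[C@@H]3[C@@H]2OCOC
A2 | alternative 1 | ketene formed from A1 by Wolff rearrangement | O=c1cc(CCc2ccccc2)oc2c1[C@H](O/C=C/c1c(C=C=O)oc(CCc3ccccc3)cc1=O)[C@@H](OC(C)(C)O3)[C@@H]3[C@@H]2OCOC
A3 | alternative 1 | 6,7-O-isopropylidene 8-O-methoxymethyl derivative of 22, 7'-hydroxyl free | O=c1cc(CCc2ccccc2)oc2c1[C@H](Oc1cc3c(=O)cc(CCc4ccccc4)oc3cc1O)[C@@H](OC(C)(C)O3)[C@@H]3[C@@H]2OCOC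
A4 | alternative 2 | tosylhydrazone of 2-[(Z)-1-{[7-(benzyloxy)-4-oxo-2-(2-phenylethyl)chromen-6-yl]oxy}-3-(isopropoxydimethylsilyl)prop-2-enyl]-4-oxo-6-(2-phenylethyl)pyran-3-carbaldehyde, aryloxy-bearing carbon left undefined | O=c1cc(CCc2ccccc2)oc(C(Oc2cc3c(=O)cc(CCc4ccccc4)oc3cc2OCc2ccccc2)/C=C\[Si](C)(C)OC(C)C)c1/C=N/NS(=O)(=O)c1ccc(C)cc1
A5 | alternative 2 | trans-5-{[7-(benzyloxy)-4-oxo-2-(2-phenylethyl)chromen-6-yl]oxy}-6-(isopropoxydimethylsilyl)-2-(2-phenylethyl)-5,6-dihydrochromen-4-one | O=c1cc(CCc2ccccc2)oc2c1[C@H](Oc1cc3c(=O)cc(CCc4ccccc4)oc3cc1OCc1ccccc1)[C@@H]([Si](C)(C)OC(C)C)C=C2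
A6 | alternative 3 | 1-methoxycyclohexene carrying the 7-(methoxymethoxy)-4-oxo-2-(2-phenylethyl)chromen-6-yloxy group at C3, a cis-isopropylidenedioxy group at C4/C5 and a methoxymethoxy group at C6, configured as in 22 | COC1=C[C@H](Oc2cc3c(=O)cc(CCc4ccccc4)oc3cc2OCOC)[C@H]2OC(C)(C)O[C@H]2[C@@H]1OCOC
A7 | alternative 3 | 2,2-dimethyl-6-(2-phenylethyl)-1,3-dioxin-4-one | CC1(C)OC(=O)C=C(CCc2ccccc2)O1
A8 | alternative 3 | 3-oxo-5-phenylpent-1-en-1-one (acylketene from A7) | O=C=CC(=O)CCc1ccccc1
A9 | alternative 3 | 6,7-O-isopropylidene 8,7'-bis-O-methoxymethyl derivative of 22 | O=c1cc(CCc2ccccc2)oc2c1[C@H](Oc1cc3c(=O)cc(CCc4ccccc4)oc3cc1OCOC)[C@@H](OC(C)(C)O3)[C@@H]3[C@@H]2OCOC
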